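Slowness is what the oak run seems to show, and you want to know what the same charge holds at the look, and whether any option pays.

the same everywhere: E 0.020 M
- oak: Q 0.020 M; the very flask that is asked about, followed so far
- birch: Q 0.010 M; run made earlier
- flask: Q 0.0200 M; time 12 h

- oak (time / h: D / %, E / %): 1.33: 35.8, 42.5; 3.00: 37.5, 40.4; 4.00: 38.1, 39.3; 6.00: 37.9, 40.2; 8.00: 38.8, 39.7
- birch (time / h: D / %, E / %): 1.50: 14.1, 64.6; 3.00: 14.2, 65.1; 5.00: 13.9, 63.9; 6.00: 13.9, 64.2; 8.00: 14.3, 64.9

(readings scatter by 0.5 percentage points)

- summer: change nothing and wait 12 h more
- winter: at 12 h take out 90% of the D then present, then wait 12 h
- spring: at 12 h add E, 50.0% of the amount charged, then wait 12 h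
- midnight: at 12 h add Q, 100% of the amount charged, then wait 12 h

- D, in percent of the E first charged, at 12 h
- which option adds most D ("none" when 2 percentage points or less is all one gets) (summer / winter / spring / midnight / none)
- D present, with what was taken out counted in, in percent of the E first charged, after winter
- D present, with what was taken out counted in, in percent of the E first charged, after spring

- what is taken out of D is counted as made
- the numbers in the tables scatter by 0.5 percentage points (one standard deviation)
- additions bring no volume worth counting

The bench rule says that a creeping flask wants time, so carry oak's climb forward. From its first reading to its last, D rose at a pace that promises, over the further wait,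

rise = 5.4 percentage points

That is more than the margin. But each further point of D costs at least one Q. Every E that has gone took one Q and every D took another, so you can subtract, counting these two uses of Q and no other:

free Q = Q charged per E charged, less the E consumed, less D

oak, last reading: 0.9 points
birch, last reading: 0.6 points

Both are readings, each with a scatter of 0.5 points on every term. The border is the ratio of free Q to the promised rise, 0.167. In oak, control has passed from time to Q, the limiting reagent, because the free Q read there is below the margin. So I expect waiting to bring less than the margin, and taking out D or adding E puts no Q in. My figure for now, and for D after each of these options, is the mean of oak's readings from 4.00 h on, 38.3%. Adding Q supplies 100 points.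

The forecast stands higher than my figure, with 38.8% for now, 39% after winter and 39% after spring. It names midnight as best: “Only adding Q makes substantially more D”.

    E + Q → G (k = 160 L mol⁻¹ h⁻¹)
    Q + G → D (k = 400 L mol⁻¹ h⁻¹)
    Q + D ⇌ L (K = 93.0 L mol⁻¹, k = 690 L mol⁻¹ h⁻¹)
    Q + D → X (k = 13.0 L mol⁻¹ h⁻¹)

The flask gives 38.5%, with 38.5% after winter and 38.5% after spring, while midnight adds 42 points and summer 0 points. The balance, which gave 0.9 points on oak's last reading and has no term for X, comes on the flask at the look to 1.9 points, with Q at 0% and X at 0.959%. Take the neighbour charged with 0.034 M of E, at 0.588 equiv of Q. Its balance leaves 0.48 points, with Q at 0%. That neighbour ends with D at 18.4% and E at 60%.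

(All runs were computed for an exercise; scatter was added.)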